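The route rests on reading the carbocycle as a dearomatised benzoate. With C1 the ring carbon carrying C7 (the CH2OBz carbon), C2 the alkene CH and C3–C6 the oxygenated carbons, ring C1–C6 plus C7 is the carbon skeleton of ethyl benzoate: C1=C2 is the one aromatic double bond that is never touched, and the cis oxygens on C6 and C5 lie on the carbons ortho and meta to C1. Toluene dioxygenase exploits exactly this feature, adding O2 across C5–C6 of the flat, achiral ester to give in one operation an enantiopure cis-diol diene with both stereocentres set. Face-selective epoxidation, hydrolytic opening, reduction and two site-selective benzoylations complete the synthesis.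

Key step: step 1

Remark: every intermediate keeps the ring locants of the target (C1 bears C7, C1=C2, then C3 to C6). In step 1 the reducing equivalents are assumed to come from the cells' own NADH, regenerated from the glucose feed.

Step 1
Reactants: 1 ethyl benzoate
Product: 2 ethyl (5S,6R)-5,6-dihydroxycyclohexa-1,3-diene-1-carboxylate (cis-diol)
Conditions: E. coli JM109(pDTG601A) whole cells expressing toluene dioxygenase (IPTG-induced), glucose-fed aerated fermentation, pH 7, 35 °C; cells spun off, broth extracted with base-washed EtOAc
Reagents that add atoms: dioxygen, O=O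
Why: The non-haem iron oxygenase component of toluene dioxygenase, fed with electrons from cellular NADH through its reductase and ferredoxin partners, activates O2 at the iron centre and delivers both oxygen atoms to the same face of the ortho/meta C–C bond of the bound arene, so the C6–O and C5–O bonds form suprafacially and the benzene ring is left as a 1,3-diene still conjugated to the ester. The closest known reaction type is the whole-cell cis-dihydroxylation of monosubstituted benzenes (halobenzenes, toluene, benzoate esters) by recombinant E. coli carrying the dioxygenase genes without the diol dehydrogenase. No ring is closed: the benzene ring itself becomes the cyclohexadiene that carries C7. C5 and C6 are both set by the enzyme, whose active site holds the single substituent in a fixed pocket and so exposes one enantiotopic face, giving the (5S,6R) cis-diol whose C5/C6 arrangement is that of the target. The step needs ortho/meta regioselectivity, complete facial selectivity and no further oxidation; the first two follow from the fit of a benzene bearing one medium-sized substituent in the active site, the third from the missing dehydrogenase. The extract is kept free of acid because the diene diol loses water to phenols.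

Step 2
Reactants: 2 ethyl (5S,6R)-5,6-dihydroxycyclohexa-1,3-diene-1-carboxylate
Product: 3 ethyl (5S,6R)-5,6-(isopropylidenedioxy)cyclohexa-1,3-diene-1-carboxylate (cis-fused acetonide)
Conditions: 2,2-dimethoxypropane, TsOH·H2O (cat.), acetone, 0 °C to rt, short contact; Et3N quench; concentrated cold and carried on at once
Reagents that add atoms: 2,2-dimethoxypropane, COC(C)(C)OC
Why: Acid-catalysed transketalisation closes the dioxolane on the cis-5,6-diol without touching a stereocentre, and the brief, cold, base-quenched protocol outruns both dehydration of the diol to a phenol and Diels–Alder dimerisation of the diene product.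

Step 3
Reactants: 3 ethyl (5S,6R)-5,6-(isopropylidenedioxy)cyclohexa-1,3-diene-1-carboxylate
Product: 4 ethyl (3R,4R,5R,6R)-3,4-epoxy-5,6-(isopropylidenedioxy)cyclohex-1-ene-1-carboxylate (epoxide oxygen on the face opposite the dioxolane)
Conditions: mCPBA (1.3 equiv), CH2Cl2 / aq. NaHCO3 (two-phase), 0 °C to rt
Reagents that add atoms: mCPBA, O=C(OO)c1cccc(Cl)c1
Why: In this Prilezhaev epoxidation the electrophilic peracid takes the electron-richer C3=C4 alkene and not the ester-deactivated C1=C2, and it approaches from the face opposite the cis-fused dioxolane, which sets C3 and C4 with the new oxygen anti to O5/O6; the bicarbonate phase keeps the acid by-product from opening the vinyl epoxide.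

Step 4
Reactants: 4 ethyl (3R,4R,5R,6R)-3,4-epoxy-5,6-(isopropylidenedioxy)cyclohex-1-ene-1-carboxylate
Product: 5 ethyl (3S,4R,5S,6R)-3,4-dihydroxy-5,6-(isopropylidenedioxy)cyclohex-1-ene-1-carboxylate (O3 on the face of O5/O6, O4 on the other face)
Conditions: HClO4 (70% aq., 5 mol%), THF–H2O 3:1, 0 °C; NaHCO3 quench as soon as 4 is consumed
Reagents that add atoms: water, O
Why: This is an acid-catalysed SN2-type opening of an epoxide lying at the gamma and delta carbons of an unsaturated ester, in which water enters at the allylic carbon C3 from the face opposite the epoxide oxygen (inversion at C3, C4–O untouched) because C4 is shielded and inductively deactivated by the neighbouring dioxolane and the conjugated ester disfavours an allyl cation; the cold, dilute, briefly applied acid leaves the cis-fused acetonide and the ester intact.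

Step 5
Reactants: 5 ethyl (3S,4R,5S,6R)-3,4-dihydroxy-5,6-(isopropylidenedioxy)cyclohex-1-ene-1-carboxylate
Product: 6 (3S,4R,5S,6R)-1-(hydroxymethyl)-5,6-(isopropylidenedioxy)cyclohex-1-ene-3,4-diol
Conditions: i-Bu2AlH (4.5 equiv), CH2Cl2–toluene, −78 to −40 °C; EtOAc quench, then aqueous potassium sodium tartrate (KNaC4H4O6), EtOAc extraction
Reagents that add atoms: none
Why: 1,2-Reduction of an unsaturated ester by i-Bu2AlH in a non-coordinating solvent at low temperature gives the primary allylic alcohol without conjugate reduction, the two free hydroxyls merely consuming hydride as aluminium alkoxides while the acetonide and all stereocentres are untouched.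

Step 6
Reactants: 6 (3S,4R,5S,6R)-1-(hydroxymethyl)-5,6-(isopropylidenedioxy)cyclohex-1-ene-3,4-diol; 7 benzoyl chloride
Product: 8 [(3S,4R,5S,6R)-3,4-dihydroxy-5,6-(isopropylidenedioxy)cyclohex-1-en-1-yl]methyl benzoate
Conditions: 7 (1.05 equiv), 2,4,6-collidine, CH2Cl2, −78 to −20 °C (no DMAP)
Reagents that add atoms: none
Why: Kinetically controlled acylation with one equivalent of acyl chloride and a hindered weak base at low temperature discriminates the unhindered primary allylic hydroxyl O7 from the two secondary hydroxyls O3 and O4.

Step 7
Reactants: 8 [(3S,4R,5S,6R)-3,4-dihydroxy-5,6-(isopropylidenedioxy)cyclohex-1-en-1-yl]methyl benzoate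
Product: 9 [(3S,4R,5R,6R)-3,4,5,6-tetrahydroxycyclohex-1-en-1-yl]methyl benzoate
Conditions: AcOH–H2O 4:1, 45 °C; volatiles removed with toluene
Reagents that add atoms: none
Why: Mild aqueous-acid hydrolysis cleaves the cis-fused isopropylidene ketal, while the benzoate and the allylic C–O bonds are stable to acetic acid and acyl migration, a base-mediated process, does not set in.

Step 8
Reactants: 9 [(3S,4R,5R,6R)-3,4,5,6-tetrahydroxycyclohex-1-en-1-yl]methyl benzoate; 7 benzoyl chloride
Product: 11 [(3S,4R,5R,6R)-5-(benzoyloxy)-3,4,6-trihydroxycyclohex-1-en-1-yl]methyl benzoate (target), via 5,6-O-dibutylstannylene acetal 10 (not isolated)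
Conditions: Bu2SnO (1.05 equiv), toluene (a little 1,4-dioxane for solubility), reflux, Dean–Stark removal of water; then 7 (1.0 equiv), toluene–1,4-dioxane, 0 °C to rt, no amine base; neutral work-up
Reagents that add atoms: none
Why: In this tin-mediated regioselective acylation only O5/O6 of the four hydroxyls are cis and close the favoured five-membered dibutylstannylene ring, within which the equatorial O5 is the nucleophilic oxygen and the pseudoaxial O6 stays tin-bound, the same preference that directs acyl chlorides to the equatorial oxygen of the cis-diol in galactopyranosides; methanol is avoided so that the C7 benzoate is not exposed to tin-catalysed transesterification.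

Compound list
1 | ethyl benzoate | CCOC(=O)c1ccccc1 | starting material
2 | ethyl (5S,6R)-5,6-dihydroxycyclohexa-1,3-diene-1-carboxylate | CCOC(=O)C1=CC=C[C@H](O)[C@@H]1O | intermediate
3 | ethyl (5S,6R)-5,6-(isopropylidenedioxy)cyclohexa-1,3-diene-1-carboxylate | CCOC(=O)C1=CC=C[C@@H]2OC(C)(C)O[C@H]12 | intermediate
4 | ethyl (3R,4R,5R,6R)-3,4-epoxy-5,6-(isopropylidenedioxy)cyclohex-1-ene-1-carboxylate, epoxide anti to the dioxolane | CCOC(=O)C1=C[C@H]3O[C@H]3[C@@H]2OC(C)(C)O[C@H]12 | intermediate
5 | ethyl (3S,4R,5S,6R)-3,4-dihydroxy-5,6-(isopropylidenedioxy)cyclohex-1-ene-1-carboxylate | CCOC(=O)C1=C[C@H](O)[C@@H](O)[C@@H]2OC(C)(C)O[C@H]12 | intermediate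
6 | (3S,4R,5S,6R)-1-(hydroxymethyl)-5,6-(isopropylidenedioxy)cyclohex-1-ene-3,4-diol | OCC1=C[C@H](O)[C@@H](O)[C@@H]2OC(C)(C)O[C@H]12 | intermediate
7 | benzoyl chloride | O=C(Cl)c1ccccc1 | starting material
8 | [(3S,4R,5S,6R)-3,4-dihydroxy-5,6-(isopropylidenedioxy)cyclohex-1-en-1-yl]methyl benzoate | O=C(OCC1=C[C@H](O)[C@@H](O)[C@@H]2OC(C)(C)O[C@H]12)c1ccccc1 | intermediate
9 | [(3S,4R,5R,6R)-3,4,5,6-tetrahydroxycyclohex-1-en-1-yl]methyl benzoate | O=C(OCC1=C[C@H](O)[C@@H](O)[C@H](O)[C@@H]1O)c1ccccc1 | intermediate
10 | 5,6-O-dibutylstannylene acetal of 9 (written as the monomer) | O=C(OCC1=C[C@H](O)[C@@H](O)[C@@H]2O[Sn](CCCC)(CCCC)O[C@H]12)c1ccccc1 | intermediate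
11 | [(3S,4R,5R,6R)-5-(benzoyloxy)-3,4,6-trihydroxycyclohex-1-en-1-yl]methyl benzoate, CNP0198957.7 | O=C(OCC1=C[C@H](O)[C@@H](O)[C@H](OC(=O)c2ccccc2)[C@@H]1O)c1ccccc1 | target

Total step count: 8. Longest linear sequence: 8 steps (1 to 11); benzoyl chloride 7 is bought and used in steps 6 and 8.

Steps most likely to fail

Step 8. The benzoyl group may be spread over O3 or O4 if the tin does not settle cleanly on the cis O5/O6 pair, or the new ester may migrate to a neighbouring hydroxyl during work-up. The fallback removes the competing hydroxyls and sets out from 8. Both secondary hydroxyls are silylated (TBSOTf, 2,6-lutidine, CH2Cl2, 0 °C) to the 3,4-bis(tert-butyldimethylsilyl) ether acetonide F1. The acetonide is cleaved with cold TFA–H2O 9:1 in CH2Cl2, which secondary silyl ethers should survive, giving the 3,4-bis-silylated cis-5,6-diol F2. Its only diol is benzoylated at the equatorial O5 under tin catalysis (Me2SnCl2 5 mol%, 7, i-Pr2NEt, THF, rt) to the 3,4-bis-silylated 5,7-dibenzoate F3. Desilylation with HF·pyridine in THF (0 °C to rt), acidic conditions under which esters do not migrate, returns to the route at 11.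

Step 4. Hydrolysis of the ester-deactivated epoxide may be slow enough for loss of the acetonide to compete, which would erase the distinction between the two diol pairs. The fallback replaces water by a carboxylate under buffered, non-hydrolytic conditions and sets out from 4. CsOAc and AcOH in DMF at 60 °C should open the epoxide at allylic C3 with inversion to ethyl 3-O-acetyl-4-hydroxy-5,6-(isopropylidenedioxy)cyclohex-1-ene-1-carboxylate F4. Excess i-Bu2AlH (CH2Cl2, −78 to 0 °C) then reduces the ring ester and cleaves the acetate in the same operation, so the sequence rejoins the route at 6 with no extra step.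

Step 6. Acylation may fail to discriminate between the primary O7 and the allylic secondary O3, giving over- or mis-benzoylated material. The fallback exchanges reagent control for enzyme control: from 6, transesterification with vinyl benzoate catalysed by immobilised Candida antarctica lipase B (THF–MTBE, 40 °C) acylates only the primary hydroxyl and arrives directly at 8. This detour makes no new compound, F0.

Further compounds
F1 | step 8 | [(3S,4S,5R,6R)-3,4-bis(tert-butyldimethylsilyloxy)-5,6-(isopropylidenedioxy)cyclohex-1-en-1-yl]methyl benzoate | O=C(OCC1=C[C@H](O[Si](C)(C)C(C)(C)C)[C@@H](O[Si](C)(C)C(C)(C)C)[C@@H]2OC(C)(C)O[C@H]12)c1ccccc1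
F2 | step 8 | [3,4-bis(tert-butyldimethylsilyloxy)-5,6-dihydroxycyclohex-1-en-1-yl]methyl benzoate, ring configuration as in 9 | O=C(OCC1=C[C@H](O[Si](C)(C)C(C)(C)C)[C@@H](O[Si](C)(C)C(C)(C)C)[C@H](O)[C@@H]1O)c1ccccc1
F3 | step 8 | [5-(benzoyloxy)-3,4-bis(tert-butyldimethylsilyloxy)-6-hydroxycyclohex-1-en-1-yl]methyl benzoate, ring configuration as in 11 | O=C(OCC1=C[C@H](O[Si](C)(C)C(C)(C)C)[C@@H](O[Si](C)(C)C(C)(C)C)[C@H](OC(=O)c2ccccc2)[C@@H]1O)c1ccccc1
F4 | step 4 | ethyl 3-O-acetyl-4-hydroxy-5,6-(isopropylidenedioxy)cyclohex-1-ene-1-carboxylate, ring configuration as in 5 | CCOC(=O)C1=C[C@H](OC(C)=O)[C@@H](O)[C@@H]2OC(C)(C)O[C@H]12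
F0 | step 6 | none | none
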